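**Retrosynthetic overview**
1. The 36-membered lactone ring (C1–C35 plus the ring oxygen) is closed last by ring-closing metathesis at C14=C15, and the alkene is then reduced. This is possible because C14 is the CH2 next to carbinol C13 and C15 is the second CH2 from carbinol C17 (syn-1,5-diol C13/C17), so the two ends are a vinyl carbinol and an allyl carbinol; the only other alkene, the trisubstituted C2=C3 enoate, is inert.
2. The ester O35–C1 is made intermolecularly from the C35 alcohol (right wing, C15–C40) and a C1–C14 2-ynoic acid (left wing); the (Z)-C2=C3(Me) unit then comes from syn-carbocupration.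
3. Left wing: (R,R)-1,2:6,7-diepoxyheptane supplies C8–C14 with C9 and C13; it is opened at C8 by a dithiane (C7, then 1,3-syn reduction) and at C14 by a sulfonium ylide.
4. Right wing: the enantiomeric (S,S)-diepoxide supplies C20–C26 (mirror image of C8–C14 across C17). A silyl-dithiane linchpin (C27) joins the C15–C26 epoxide to the C28–C40 epoxide (C35/C36 by asymmetric epoxidation and Me3Al, C33 by iodocarbonate cyclisation, C29 from a malic acid-derived unit).
5. Ring order: 1,3-dioxane acetonides at C7/C9 (step 9) and C25/C27 (step 34) as temporary rings, then the macrolactone (step 38); both acetonides are removed in step 40.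

Key step: step 38

Remark (assumption): the (R,R) antipode of the cobalt salen complex is taken to leave 2-alkyloxiranes of (R) configuration unhydrolysed and the (S,S) antipode those of (S) configuration; if the sense were the reverse, the two antipodes would simply be exchanged.
Remark (names): (salen)Co(OAc) is [N,N'-bis(3,5-di-tert-butylsalicylidene)-1,2-cyclohexanediaminato]cobalt acetate (trivalent cobalt). Large intermediates are described with the target's chain locants (C1 lactone carbonyl, C35 lactone O–CH, C36 CHMe, C37–C40 butyl); their configurations are those of the corresponding target carbons, as written in the SMILES.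

**Steps**

Step 1
Reactants: 1 hepta-1,6-diene
Product: 2 2,2'-(propane-1,3-diyl)bis(oxirane) as the mixture of racemic and meso forms
Conditions: mCPBA (2.4 equiv), CH2Cl2, 0 °C → rt
Reagents that add atoms: mCPBA, O=C(OO)c1cccc(Cl)c1
Why: Prilezhaev epoxidation of both monosubstituted alkenes; stereochemistry is left open because steps 2 and 3 each select one enantiomer of the C2-symmetric diastereomer.

Step 2
Reactants: 2 2,2'-(propane-1,3-diyl)bis(oxirane)
Product: 3 (2R,2'R)-2,2'-(propane-1,3-diyl)bis(oxirane)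
Conditions: (R,R)-(salen)Co(OAc) (1 mol %), H2O (1.05 equiv), THF, 0 °C → rt; distillation
Reagents that add atoms: none
Why: Jacobsen hydrolytic kinetic resolution: the chiral cobalt salen complex should hydrolyse every (S)-configured oxirane, so only the (R,R)-bis-epoxide (future C9 and C13) survives as a bis-epoxide and is separated from the polar epoxy diol and tetraol.

Step 3
Reactants: 2 2,2'-(propane-1,3-diyl)bis(oxirane)
Product: 4 (2S,2'S)-2,2'-(propane-1,3-diyl)bis(oxirane)
Conditions: (S,S)-(salen)Co(OAc) (1 mol %), H2O (1.05 equiv), THF, 0 °C → rt; distillation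
Reagents that add atoms: none
Why: Jacobsen hydrolytic kinetic resolution with the antipodal catalyst should leave the (S,S)-bis-epoxide, which carries the future C21 and C25 centres.

Step 4
Reactants: 5 1,3-dithiane; 6 (5-chloropent-1-yn-1-yl)trimethylsilane
Product: 8 2-[5-(trimethylsilyl)pent-4-yn-1-yl]-1,3-dithiane, via 2-lithio-1,3-dithiane 7 (not isolated)
Conditions: n-BuLi, THF, −30 °C; then 6, −30 °C → rt
Reagents that add atoms: none
Why: Corey–Seebach alkylation of the lithiated dithiane with the primary chloride gives the acyl-anion equivalent of C7 carrying the masked C2–C3 alkyne.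

Step 5
Reactants: 8 2-[5-(trimethylsilyl)pent-4-yn-1-yl]-1,3-dithiane; 3 (2R,2'R)-2,2'-(propane-1,3-diyl)bis(oxirane)
Product: 10 (2R)-5-[(2R)-oxiran-2-yl]-1-{2-[5-(trimethylsilyl)pent-4-yn-1-yl]-1,3-dithian-2-yl}pentan-2-ol, via lithiated dithiane 9 (not isolated)
Conditions: t-BuLi, THF/HMPA (9:1), −78 °C; then 3 (3 equiv), −78 → −30 °C; then H2O
Reagents that add atoms: none
Why: Corey–Seebach epoxide opening: the 2-lithio-dithiane attacks the terminal carbon (C8) of one of the two homotopic oxiranes of C2-symmetric 3, used in excess to suppress double addition, and C9 is untouched.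

Step 6
Reactants: 10 (2R)-5-[(2R)-oxiran-2-yl]-1-{2-[5-(trimethylsilyl)pent-4-yn-1-yl]-1,3-dithian-2-yl}pentan-2-ol
Product: 11 (3R,7R)-8-{2-[5-(trimethylsilyl)pent-4-yn-1-yl]-1,3-dithian-2-yl}oct-1-ene-3,7-diol
Conditions: Me3S+ I− (6 equiv), n-BuLi (5.5 equiv), THF, −10 °C; then 10, −10 °C → rt
Reagents that add atoms: trimethylsulfonium iodide, C[S+](C)C.[I-]
Why: Epoxide-to-allylic-alcohol homologation: dimethylsulfonium methylide opens the remaining oxirane at its CH2 (C14) and a further equivalent of ylide induces elimination of dimethyl sulfide, giving the C13 vinyl carbinol without touching C13.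

Step 7
Reactants: 11 (3R,7R)-8-{2-[5-(trimethylsilyl)pent-4-yn-1-yl]-1,3-dithian-2-yl}oct-1-ene-3,7-diol
Product: 12 (8R,12R)-8,12-dihydroxy-1-(trimethylsilyl)tetradec-13-en-1-yn-6-one
Conditions: MeI, CaCO3, MeCN/H2O (9:1), 45 °C
Reagents that add atoms: water, O
Why: Alkylative dithioketal hydrolysis (S-methylation, then attack of water) unmasks the C7 ketone under buffered conditions that spare the silyl alkyne and the allylic alcohol.

Step 8
Reactants: 12 (8R,12R)-8,12-dihydroxy-1-(trimethylsilyl)tetradec-13-en-1-yn-6-one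
Product: 13 (6S,8R,12R)-1-(trimethylsilyl)tetradec-13-en-1-yne-6,8,12-triol
Conditions: Et2BOMe, NaBH4, THF/MeOH (4:1), −78 °C; AcOH, MeOH co-evaporation
Reagents that add atoms: none
Why: Narasaka–Prasad reduction: hydride adds axially to the six-membered diethylboron chelate of the β-hydroxy ketone, so C7 should be set 1,3-syn to C9.

Step 9
Reactants: 13 (6S,8R,12R)-1-(trimethylsilyl)tetradec-13-en-1-yne-6,8,12-triol
Product: 14 (3R)-6-{(4R,6S)-2,2-dimethyl-6-[5-(trimethylsilyl)pent-4-yn-1-yl]-1,3-dioxan-4-yl}hex-1-en-3-ol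
Conditions: 2,2-dimethoxypropane, PPTS (cat.), CH2Cl2, rt
Reagents that add atoms: 2,2-dimethoxypropane, COC(C)(C)OC
Why: Acetalisation under thermodynamic control: only the syn-1,3-diol C7/C9 can close a six-membered isopropylidene acetal with both substituents equatorial, so the C13 hydroxyl stays free.

Step 10
Reactants: 14 (3R)-6-{(4R,6S)-2,2-dimethyl-6-[5-(trimethylsilyl)pent-4-yn-1-yl]-1,3-dioxan-4-yl}hex-1-en-3-ol
Product: 15 C13 tert-butyldimethylsilyl ether of 14
Conditions: TBSCl, imidazole, DMF, rt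
Reagents that add atoms: TBSCl, CC(C)(C)[Si](C)(C)Cl
Why: Standard silylation of the remaining secondary allylic alcohol.

Step 11
Reactants: 15 C13 tert-butyldimethylsilyl ether of 14
Product: 16 tert-butyl{[(3R)-6-[(4R,6S)-2,2-dimethyl-6-(pent-4-yn-1-yl)-1,3-dioxan-4-yl]hex-1-en-3-yl]oxy}dimethylsilane
Conditions: K2CO3 (0.3 equiv), MeOH, rt
Reagents that add atoms: none
Why: Methoxide-catalysed methanolysis cleaves the alkynyl C–Si bond only; the silyl ether and the acetal are stable to these conditions.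

Step 12
Reactants: 16 tert-butyl{[(3R)-6-[(4R,6S)-2,2-dimethyl-6-(pent-4-yn-1-yl)-1,3-dioxan-4-yl]hex-1-en-3-yl]oxy}dimethylsilane
Product: 18 6-[(4S,6R)-6-{(4R)-4-[(tert-butyldimethylsilyl)oxy]hex-5-en-1-yl}-2,2-dimethyl-1,3-dioxan-4-yl]hex-2-ynoic acid, via lithium acetylide 17 (not isolated)
Conditions: n-BuLi, THF, −78 °C; then CO2 (g), −78 → 0 °C; then 0.5 M HCl to pH 3, 0 °C
Reagents that add atoms: carbon dioxide, O=C=O
Why: Deprotonation of the terminal alkyne and carboxylation of the acetylide gives the 2-ynoic acid, a geometrically blank precursor of the (Z)-enoate.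

Step 13
Reactants: 19 rac-2-(2-bromoethyl)oxirane
Product: 20 (2S)-2-(2-bromoethyl)oxirane
Conditions: (S,S)-(salen)Co(OAc) (0.5 mol %), H2O (0.55 equiv), THF, 0 °C → rt; distillation
Reagents that add atoms: none
Why: Jacobsen hydrolytic kinetic resolution should hydrolyse the (R)-oxirane and leave the (S)-oxirane, which carries the future C17 centre.

Step 14
Reactants: 20 (2S)-2-(2-bromoethyl)oxirane
Product: 21 (3R)-1-bromohex-5-en-3-ol
Conditions: CH2=CHMgBr (1.3 equiv), CuI (10 mol %), THF, −40 → −20 °C; then H2O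
Reagents that add atoms: vinylmagnesium bromide, C=C[Mg]Br
Why: Copper-catalysed Grignard opening of the oxirane at its terminal carbon (future C16), faster at low temperature than substitution of the primary bromide; C17 keeps its configuration.

Step 15
Reactants: 21 (3R)-1-bromohex-5-en-3-ol
Product: 22 {[(3R)-1-bromohex-5-en-3-yl]oxy}(tert-butyl)dimethylsilane
Conditions: TBSCl, imidazole, DMF, rt
Reagents that add atoms: TBSCl, CC(C)(C)[Si](C)(C)Cl
Why: Standard silylation, needed before the Grignard reagent is formed.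

Step 16
Reactants: 22 {[(3R)-1-bromohex-5-en-3-yl]oxy}(tert-butyl)dimethylsilane; 4 (2S,2'S)-2,2'-(propane-1,3-diyl)bis(oxirane)
Product: 24 C15–C26 hydroxy epoxide (C25–C26 oxirane; 21-OH; 17-O-TBS; C15=CH2 terminal alkene), via Grignard reagent 23 (not isolated)
Conditions: Mg, BrCH2CH2Br (cat.), THF, 40 °C; then CuI (10 mol %), 4 (3 equiv), −40 → −20 °C; then H2O
Reagents that add atoms: none
Why: Grignard formation at C19 and copper-catalysed opening of one homotopic oxirane of 4 (in excess) at its terminal carbon C20 form the C19–C20 bond; C21 and C25 come unchanged from 4.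

Step 17
Reactants: 24 C15–C26 hydroxy epoxide
Product: 25 C15–C26 epoxide (C25–C26 oxirane; 17,21-bis-O-TBS; C15=CH2 terminal alkene)
Conditions: TBSCl, imidazole, DMF, rt
Reagents that add atoms: TBSCl, CC(C)(C)[Si](C)(C)Cl
Why: Standard silylation of the C21 hydroxyl, which also removes the risk of intramolecular epoxide opening.

Step 18
Reactants: 26 (2E)-hept-2-en-1-ol
Product: 27 [(2R,3R)-3-butyloxiran-2-yl]methanol
Conditions: Ti(OiPr)4 (10 mol %), D-(−)-diethyl tartrate (12 mol %), t-BuOOH, 4 Å MS, CH2Cl2, −20 °C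
Reagents that add atoms: tert-butyl hydroperoxide, CC(C)(C)OO
Why: Sharpless asymmetric epoxidation; with the D-(−)-tartrate ligand the E-allylic alcohol should give the (2R,3R)-epoxy alcohol.

Step 19
Reactants: 27 [(2R,3R)-3-butyloxiran-2-yl]methanol
Product: 28 (2S,3S)-3-methylheptane-1,2-diol
Conditions: Me3Al (3 equiv), hexane/CH2Cl2, 0 °C → rt; aq. Rochelle salt
Reagents that add atoms: trimethylaluminium, C[Al](C)C
Why: Trimethylaluminium opens the 2,3-epoxy alcohol at C3 through the aluminium alkoxide with inversion, so the new methyl group ends anti to the hydroxyl (C36 and C35 of the target).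

Step 20
Reactants: 28 (2S,3S)-3-methylheptane-1,2-diol
Product: 30 (2S)-2-[(2S)-hexan-2-yl]oxirane, via primary tosylate 29 (not isolated)
Conditions: NaH (2.2 equiv), 1-(p-toluenesulfonyl)imidazole (1.05 equiv), THF, 0 °C → rt
Reagents that add atoms: none
Why: Selective sulfonylation of the primary alkoxide followed by intramolecular Williamson closure gives the terminal oxirane with retention at C35.

Step 21
Reactants: 30 (2S)-2-[(2S)-hexan-2-yl]oxirane
Product: 31 (4R,5S)-5-methylnon-1-en-4-ol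
Conditions: CH2=CHMgBr (1.5 equiv), CuI (10 mol %), THF, −40 → −20 °C; then H2O
Reagents that add atoms: vinylmagnesium bromide, C=C[Mg]Br
Why: Copper-catalysed Grignard opening at the terminal oxirane carbon (C34) gives the homoallylic alcohol without touching C35 or C36.

Step 22
Reactants: 31 (4R,5S)-5-methylnon-1-en-4-ol
Product: 32 tert-butyl (4R,5S)-5-methylnon-1-en-4-yl carbonate
Conditions: Boc2O, DMAP (cat.), MeCN, rt
Reagents that add atoms: di-tert-butyl dicarbonate, CC(C)(C)OC(=O)OC(=O)OC(C)(C)C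
Why: DMAP-catalysed acylation installs the internal oxygen nucleophile for step 23.

Step 23
Reactants: 32 tert-butyl (4R,5S)-5-methylnon-1-en-4-yl carbonate
Product: 33 (4R,6S)-4-[(2S)-hexan-2-yl]-6-(iodomethyl)-1,3-dioxan-2-one
Conditions: IBr (1.2 equiv), toluene, −85 °C
Reagents that add atoms: iodine monobromide, IBr
Why: Iodocarbonate cyclisation: the carbonate carbonyl oxygen opens the iodonium ion 6-exo through a chair-like transition state with both substituents equatorial and the tert-butyl group is lost, so C33–O should be set 1,3-syn to C35–O.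

Step 24
Reactants: 33 (4R,6S)-4-[(2S)-hexan-2-yl]-6-(iodomethyl)-1,3-dioxan-2-one
Product: 34 (2R,3S)-3-methyl-1-[(2S)-oxiran-2-yl]heptan-2-ol
Conditions: K2CO3 (3 equiv), MeOH, rt
Reagents that add atoms: none
Why: Methanolysis of the cyclic carbonate frees both oxygens and the C33 alkoxide displaces iodide (3-exo-tet), giving the terminal oxirane and a free C35 hydroxyl, which are thereby differentiated.

Step 25
Reactants: 34 (2R,3S)-3-methyl-1-[(2S)-oxiran-2-yl]heptan-2-ol
Product: 35 (2S)-2-{(2R,3S)-2-[(4-methoxybenzyl)oxy]-3-methylheptyl}oxirane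
Conditions: NaH, 4-methoxybenzyl chloride, Bu4NI (cat.), THF/DMF, 0 °C → rt
Reagents that add atoms: 4-methoxybenzyl chloride, COc1ccc(CCl)cc1
Why: Williamson etherification protects O35 with a group that can later be removed oxidatively in the presence of silyl ethers, acetals and alkenes.

Step 26
Reactants: 36 2-[(4S)-2,2-dimethyl-1,3-dioxolan-4-yl]ethan-1-ol
Product: 37 (4S)-4-(2-bromoethyl)-2,2-dimethyl-1,3-dioxolane
Conditions: CBr4, PPh3, 2,6-lutidine (cat.), CH2Cl2, 0 °C
Reagents that add atoms: carbon tetrabromide, BrC(Br)(Br)Br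
Why: Appel reaction converts the primary alcohol of the malic acid-derived building block (future C29) into the bromide without touching the acetal.

Step 27
Reactants: 37 (4S)-4-(2-bromoethyl)-2,2-dimethyl-1,3-dioxolane; 35 (2S)-2-{(2R,3S)-2-[(4-methoxybenzyl)oxy]-3-methylheptyl}oxirane
Product: 39 C28–C40 acetonide alcohol (28,29-O-isopropylidene; 33-OH; 35-O-PMB), via Grignard reagent 38 (not isolated)
Conditions: Mg, THF, 40 °C; then CuI (10 mol %), 35, −40 → −20 °C; then H2O
Reagents that add atoms: none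
Why: Grignard formation and copper-catalysed opening of the oxirane at C32 join C31 to C32; C29 comes from the dioxolane and C33 keeps its configuration.

Step 28
Reactants: 39 C28–C40 acetonide alcohol
Product: 40 C28–C40 acetonide silyl ether (28,29-O-isopropylidene; 33-O-TBS; 35-O-PMB)
Conditions: TBSCl, imidazole, DMF, 40 °C
Reagents that add atoms: TBSCl, CC(C)(C)[Si](C)(C)Cl
Why: Standard silylation of the C33 hydroxyl.

Step 29
Reactants: 40 C28–C40 acetonide silyl ether
Product: 41 C28–C40 28,29-diol (33-O-TBS; 35-O-PMB)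
Conditions: AcOH/H2O/THF (3:1:1), 45 °C
Reagents that add atoms: none
Why: Mild acid hydrolysis removes the terminal dioxolane, which is far more labile than the secondary silyl ether and the benzyl-type ether.

Step 30
Reactants: 41 C28–C40 28,29-diol
Product: 43 C28–C40 epoxide (C28–C29 oxirane; 33-O-TBS; 35-O-PMB), via primary tosylate 42 (not isolated)
Conditions: NaH (2.2 equiv), 1-(p-toluenesulfonyl)imidazole (1.05 equiv), THF, 0 °C → rt
Reagents that add atoms: none
Why: Selective sulfonylation of the primary alkoxide and intramolecular Williamson closure give the terminal oxirane with retention at C29.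

Step 31
Reactants: 44 tert-butyl(1,3-dithian-2-yl)dimethylsilane; 43 C28–C40 epoxide; 25 C15–C26 epoxide
Product: 48 C15–C40 dithiane alcohol (C27 1,3-dithiane; 25-OH; 17,21,29,33-tetra-O-TBS; 35-O-PMB), via lithiated silyl dithiane 45 (not isolated), via lithium alkoxide adduct 46 (not isolated), via Brook-shifted lithio dithiane 47 (not isolated)
Conditions: t-BuLi, Et2O, −78 → −45 °C; then 43, −78 → −25 °C; then 25, HMPA, THF, −78 °C → rt; then H2O
Reagents that add atoms: none
Why: Anion relay three-component coupling: the lithiated 2-silyl dithiane opens 43 at C28, HMPA triggers the 1,4-Brook rearrangement that silylates O29 and regenerates a dithiane anion, and this opens 25 at C26; all stereocentres come from the epoxides.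

Step 32
Reactants: 48 C15–C40 dithiane alcohol
Product: 49 C15–C40 β-hydroxy ketone (C27 ketone; 25-OH)
Conditions: MeI, CaCO3, MeCN/H2O (9:1), 45 °C
Reagents that add atoms: water, O
Why: Alkylative dithioketal hydrolysis unmasks the C27 ketone under buffered conditions compatible with the silyl ethers, the benzyl-type ether and the terminal alkene.

Step 33
Reactants: 49 C15–C40 β-hydroxy ketone
Product: 50 C15–C40 25,27-diol
Conditions: Et2BOMe, NaBH4, THF/MeOH (4:1), −78 °C; AcOH, MeOH co-evaporation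
Reagents that add atoms: none
Why: Narasaka–Prasad reduction through the diethylboron chelate of the free C25 hydroxyl and the ketone should set C27 syn to C25, and hence anti to the silylated C29 oxygen.

Step 34
Reactants: 50 C15–C40 25,27-diol
Product: 51 C15–C40 25,27-O-isopropylidene acetal (35-O-PMB)
Conditions: 2,2-dimethoxypropane, PPTS (cat.), CH2Cl2, rt
Reagents that add atoms: 2,2-dimethoxypropane, COC(C)(C)OC
Why: Acetalisation of the syn-1,3-diol as its six-membered isopropylidene acetal.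

Step 35
Reactants: 51 C15–C40 25,27-O-isopropylidene acetal
Product: 52 right-wing alcohol (35-OH; 17,21,29,33-tetra-O-TBS; 25,27-acetonide; C15=CH2)
Conditions: DDQ, CH2Cl2/pH 7 buffer (10:1), 0 °C
Reagents that add atoms: none
Why: Oxidative cleavage of the 4-methoxybenzyl ether by DDQ frees only the C35 hydroxyl.

Step 36
Reactants: 18 6-[(4S,6R)-6-{(4R)-4-[(tert-butyldimethylsilyl)oxy]hex-5-en-1-yl}-2,2-dimethyl-1,3-dioxan-4-yl]hex-2-ynoic acid; 52 right-wing alcohol
Product: 53 seco 2-ynoate ester (O35–C1 ester; C2≡C3; terminal alkenes at C14 and C15)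
Conditions: DCC, DMAP (cat.), CH2Cl2, −20 → 0 °C
Reagents that add atoms: none
Why: Steglich esterification of the unhindered, activated ynoic acid with the hindered secondary alcohol; an ynoic acid has no alkene geometry to lose on activation.

Step 37
Reactants: 53 seco 2-ynoate ester
Product: 54 seco (2Z)-3-methyl-2-enoate ester
Conditions: CuI (2.2 equiv), MeLi (4.4 equiv), THF, 0 °C; then 53, −78 °C; then MeOH/aq. NH4Cl at −78 °C
Reagents that add atoms: lithium dimethylcuprate, [Li+].C[Cu-]C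
Why: Syn-carbocupration of the ynoate at −78 °C places methyl on C3 and copper on C2 on the same side, and protonation with retention puts the C4 chain cis to the ester, which is the (Z)-enoate.

Step 38
Reactants: 54 seco (2Z)-3-methyl-2-enoate ester
Product: 55 protected macrolactone with C14=C15 (E/Z mixture)
Conditions: second-generation Grubbs catalyst RuCl2(=CHPh)(H2IMes)(PCy3) (2 × 10 mol %), toluene (0.5 mM), 80 °C, argon sparge
Reagents that add atoms: none
Why: Alkene metathesis by the Chauvin mechanism: the ruthenium alkylidene loads at the unhindered C15 allyl terminus and the resulting carbene closes onto the C14 vinyl group of the C13 silyl ether through a ruthenacyclobutane, releasing ethene. The closest known reaction type is macrocyclising ring-closing metathesis of ester-linked dienes bearing allylic and homoallylic silyl ethers to large macrolides. The only ring closed is the 36-membered lactone (C1–C35 and the ring oxygen), by end-to-end macrocyclisation of the acyclic seco ester between two monosubstituted alkenes. No stereocentre is created, and the geometry of the new C14=C15 bond is irrelevant because step 39 erases it. The selectivities needed are ring closure over oligomerisation, secured by 0.5 mM concentration, portionwise catalyst and ethene removal, and chemoselectivity among the alkenes, secured because the only other C=C (C2=C3) is a trisubstituted, electron-poor enoate that does not engage the catalyst. All hydroxyls are capped as silyl ethers or acetals, so ruthenium hydride isomerisation of a free allylic alcohol cannot intervene.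

Step 39
Reactants: 55 protected macrolactone with C14=C15
Product: 56 protected macrolactone (C14–C15 saturated)
Conditions: 2-nitrobenzenesulfonohydrazide (excess, in portions), Et3N, CH2Cl2, rt
Reagents that add atoms: none
Why: Diimide reduction (concerted syn transfer of H2) should take place at the isolated 1,2-disubstituted C14=C15 alkene much faster than at the trisubstituted conjugated C2=C3 enoate.

Step 40
Reactants: 56 protected macrolactone
Product: 57 CNP0126363.4
Conditions: HF (48 % aq.), MeCN, 0 °C → rt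
Reagents that add atoms: none
Why: Global deprotection: aqueous HF cleaves the five silyl ethers and hydrolyses both isopropylidene acetals under conditions that should leave the lactone and the (Z)-enoate untouched.

**Compound list**
1 | hepta-1,6-diene | C=CCCCC=C | starting material
2 | 2,2'-(propane-1,3-diyl)bis(oxirane), racemic and meso forms together | C1OC1CCCC1CO1 | intermediate
3 | (2R,2'R)-2,2'-(propane-1,3-diyl)bis(oxirane) | C1O[C@@H]1CCC[C@@H]2CO2 | intermediate
4 | (2S,2'S)-2,2'-(propane-1,3-diyl)bis(oxirane) | C1O[C@H]1CCC[C@H]2CO2 | intermediate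
5 | 1,3-dithiane | C1CSCSC1 | starting material
6 | (5-chloropent-1-yn-1-yl)trimethylsilane | C[Si](C)(C)C#CCCCCl | starting material
7 | 2-lithio-1,3-dithiane | [Li]C1SCCCS1 | intermediate
8 | 2-[5-(trimethylsilyl)pent-4-yn-1-yl]-1,3-dithiane | C[Si](C)(C)C#CCCCC1SCCCS1 | intermediate
9 | 2-lithio-2-[5-(trimethylsilyl)pent-4-yn-1-yl]-1,3-dithiane | C[Si](C)(C)C#CCCCC1([Li])SCCCS1 | intermediate
10 | (2R)-5-[(2R)-oxiran-2-yl]-1-{2-[5-(trimethylsilyl)pent-4-yn-1-yl]-1,3-dithian-2-yl}pentan-2-ol | C[Si](C)(C)C#CCCCC1(SCCCS1)C[C@H](O)CCC[C@@H]2CO2 | intermediate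
11 | (3R,7R)-8-{2-[5-(trimethylsilyl)pent-4-yn-1-yl]-1,3-dithian-2-yl}oct-1-ene-3,7-diol | C[Si](C)(C)C#CCCCC1(SCCCS1)C[C@H](O)CCC[C@@H](O)C=C | intermediate
12 | (8R,12R)-8,12-dihydroxy-1-(trimethylsilyl)tetradec-13-en-1-yn-6-one | C[Si](C)(C)C#CCCCC(=O)C[C@H](O)CCC[C@@H](O)C=C | intermediate
13 | (6S,8R,12R)-1-(trimethylsilyl)tetradec-13-en-1-yne-6,8,12-triol | C[Si](C)(C)C#CCCC[C@H](O)C[C@H](O)CCC[C@@H](O)C=C | intermediate
14 | (3R)-6-{(4R,6S)-2,2-dimethyl-6-[5-(trimethylsilyl)pent-4-yn-1-yl]-1,3-dioxan-4-yl}hex-1-en-3-ol | C[Si](C)(C)C#CCCC[C@H]1C[C@@H](CCC[C@@H](O)C=C)OC(C)(C)O1 | intermediate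
15 | tert-butyldimethylsilyl ether of 14 at the C13 hydroxyl | C[Si](C)(C)C#CCCC[C@H]1C[C@@H](CCC[C@@H](O[Si](C)(C)C(C)(C)C)C=C)OC(C)(C)O1 | intermediate
16 | tert-butyl{[(3R)-6-[(4R,6S)-2,2-dimethyl-6-(pent-4-yn-1-yl)-1,3-dioxan-4-yl]hex-1-en-3-yl]oxy}dimethylsilane | C#CCCC[C@H]1C[C@@H](CCC[C@@H](O[Si](C)(C)C(C)(C)C)C=C)OC(C)(C)O1 | intermediate
17 | lithium acetylide of 16 | [Li]C#CCCC[C@H]1C[C@@H](CCC[C@@H](O[Si](C)(C)C(C)(C)C)C=C)OC(C)(C)O1 | intermediate
18 | 6-[(4S,6R)-6-{(4R)-4-[(tert-butyldimethylsilyl)oxy]hex-5-en-1-yl}-2,2-dimethyl-1,3-dioxan-4-yl]hex-2-ynoic acid (left wing, C1–C14) | OC(=O)C#CCCC[C@H]1C[C@@H](CCC[C@@H](O[Si](C)(C)C(C)(C)C)C=C)OC(C)(C)O1 | intermediate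
19 | rac-2-(2-bromoethyl)oxirane | BrCCC1CO1 | starting material
20 | (2S)-2-(2-bromoethyl)oxirane | BrCC[C@H]1CO1 | intermediate
21 | (3R)-1-bromohex-5-en-3-ol | BrCC[C@H](O)CC=C | intermediate
22 | {[(3R)-1-bromohex-5-en-3-yl]oxy}(tert-butyl)dimethylsilane | BrCC[C@H](O[Si](C)(C)C(C)(C)C)CC=C | intermediate
23 | {(3R)-3-[(tert-butyldimethylsilyl)oxy]hex-5-en-1-yl}magnesium bromide | Br[Mg]CC[C@H](O[Si](C)(C)C(C)(C)C)CC=C | intermediate
24 | C15–C26 hydroxy epoxide: C25–C26 oxirane, 21-OH, 17-O-TBS, C15=CH2 | C1O[C@H]1CCC[C@H](O)CCC[C@H](O[Si](C)(C)C(C)(C)C)CC=C | intermediate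
25 | C15–C26 epoxide: C25–C26 oxirane, 17,21-bis-O-TBS, C15=CH2 | C1O[C@H]1CCC[C@H](O[Si](C)(C)C(C)(C)C)CCC[C@H](O[Si](C)(C)C(C)(C)C)CC=C | intermediate
26 | (2E)-hept-2-en-1-ol | CCCC/C=C/CO | starting material
27 | [(2R,3R)-3-butyloxiran-2-yl]methanol | CCCC[C@H]1O[C@@H]1CO | intermediate
28 | (2S,3S)-3-methylheptane-1,2-diol | CCCC[C@H](C)[C@H](O)CO | intermediate
29 | (2S,3S)-2-hydroxy-3-methylheptyl 4-methylbenzenesulfonate | CCCC[C@H](C)[C@H](O)COS(=O)(=O)c1ccc(C)cc1 | intermediate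
30 | (2S)-2-[(2S)-hexan-2-yl]oxirane | CCCC[C@H](C)[C@H]1CO1 | intermediate
31 | (4R,5S)-5-methylnon-1-en-4-ol | CCCC[C@H](C)[C@H](O)CC=C | intermediate
32 | tert-butyl (4R,5S)-5-methylnon-1-en-4-yl carbonate | CCCC[C@H](C)[C@H](OC(=O)OC(C)(C)C)CC=C | intermediate
33 | (4R,6S)-4-[(2S)-hexan-2-yl]-6-(iodomethyl)-1,3-dioxan-2-one | CCCC[C@H](C)[C@H]1C[C@@H](CI)OC(=O)O1 | intermediate
34 | (2R,3S)-3-methyl-1-[(2S)-oxiran-2-yl]heptan-2-ol | CCCC[C@H](C)[C@H](O)C[C@H]1CO1 | intermediate
35 | (2S)-2-{(2R,3S)-2-[(4-methoxybenzyl)oxy]-3-methylheptyl}oxirane | CCCC[C@H](C)[C@H](OCc1ccc(OC)cc1)C[C@H]1CO1 | intermediate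
36 | 2-[(4S)-2,2-dimethyl-1,3-dioxolan-4-yl]ethan-1-ol | OCC[C@H]1COC(C)(C)O1 | starting material
37 | (4S)-4-(2-bromoethyl)-2,2-dimethyl-1,3-dioxolane | BrCC[C@H]1COC(C)(C)O1 | intermediate
38 | {2-[(4S)-2,2-dimethyl-1,3-dioxolan-4-yl]ethyl}magnesium bromide | Br[Mg]CC[C@H]1COC(C)(C)O1 | intermediate
39 | C28–C40 acetonide alcohol: 28,29-O-isopropylidene, 33-OH, 35-O-(4-methoxybenzyl) | CCCC[C@H](C)[C@H](OCc1ccc(OC)cc1)C[C@H](O)CCC[C@H]1COC(C)(C)O1 | intermediate
40 | C28–C40 acetonide silyl ether: 28,29-O-isopropylidene, 33-O-TBS, 35-O-(4-methoxybenzyl) | CCCC[C@H](C)[C@H](OCc1ccc(OC)cc1)C[C@H](O[Si](C)(C)C(C)(C)C)CCC[C@H]1COC(C)(C)O1 | intermediate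
41 | C28–C40 28,29-diol: 33-O-TBS, 35-O-(4-methoxybenzyl) | CCCC[C@H](C)[C@H](OCc1ccc(OC)cc1)C[C@H](O[Si](C)(C)C(C)(C)C)CCC[C@H](O)CO | intermediate
42 | 28-O-tosylate of 41 | CCCC[C@H](C)[C@H](OCc1ccc(OC)cc1)C[C@H](O[Si](C)(C)C(C)(C)C)CCC[C@H](O)COS(=O)(=O)c1ccc(C)cc1 | intermediate
43 | C28–C40 epoxide: C28–C29 oxirane, 33-O-TBS, 35-O-(4-methoxybenzyl) | CCCC[C@H](C)[C@H](OCc1ccc(OC)cc1)C[C@H](O[Si](C)(C)C(C)(C)C)CCC[C@H]1CO1 | intermediate
44 | tert-butyl(1,3-dithian-2-yl)dimethylsilane | CC(C)(C)[Si](C)(C)C1SCCCS1 | starting material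
45 | tert-butyl(2-lithio-1,3-dithian-2-yl)dimethylsilane | CC(C)(C)[Si](C)(C)C1([Li])SCCCS1 | intermediate
46 | lithium C29 alkoxide from 45 and 43 (2-TBS-1,3-dithian-2-yl on C28) | CCCC[C@H](C)[C@H](OCc1ccc(OC)cc1)C[C@H](O[Si](C)(C)C(C)(C)C)CCC[C@H](O[Li])CC1(SCCCS1)[Si](C)(C)C(C)(C)C | intermediate
47 | C27-lithio-1,3-dithiane with 29-O-TBS (after 1,4-silyl shift) | CCCC[C@H](C)[C@H](OCc1ccc(OC)cc1)C[C@H](O[Si](C)(C)C(C)(C)C)CCC[C@H](O[Si](C)(C)C(C)(C)C)CC1([Li])SCCCS1 | intermediate
48 | C15–C40 dithiane alcohol: C27 1,3-dithiane, 25-OH, 17,21,29,33-tetra-O-TBS, 35-O-(4-methoxybenzyl), C15=CH2 | CCCC[C@H](C)[C@H](OCc1ccc(OC)cc1)C[C@H](O[Si](C)(C)C(C)(C)C)CCC[C@H](O[Si](C)(C)C(C)(C)C)CC1(SCCCS1)C[C@@H](O)CCC[C@H](O[Si](C)(C)C(C)(C)C)CCC[C@H](O[Si](C)(C)C(C)(C)C)CC=C | intermediate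
49 | C15–C40 β-hydroxy ketone: C27 ketone, 25-OH, otherwise as 48 | CCCC[C@H](C)[C@H](OCc1ccc(OC)cc1)C[C@H](O[Si](C)(C)C(C)(C)C)CCC[C@H](O[Si](C)(C)C(C)(C)C)CC(=O)C[C@@H](O)CCC[C@H](O[Si](C)(C)C(C)(C)C)CCC[C@H](O[Si](C)(C)C(C)(C)C)CC=C | intermediate
50 | C15–C40 25,27-syn-diol, otherwise as 48 | CCCC[C@H](C)[C@H](OCc1ccc(OC)cc1)C[C@H](O[Si](C)(C)C(C)(C)C)CCC[C@H](O[Si](C)(C)C(C)(C)C)C[C@@H](O)C[C@@H](O)CCC[C@H](O[Si](C)(C)C(C)(C)C)CCC[C@H](O[Si](C)(C)C(C)(C)C)CC=C | intermediate
51 | C15–C40 25,27-O-isopropylidene acetal, 35-O-(4-methoxybenzyl) | CCCC[C@H](C)[C@H](OCc1ccc(OC)cc1)C[C@H](O[Si](C)(C)C(C)(C)C)CCC[C@H](O[Si](C)(C)C(C)(C)C)C[C@@H]1C[C@H](CCC[C@H](O[Si](C)(C)C(C)(C)C)CCC[C@H](O[Si](C)(C)C(C)(C)C)CC=C)OC(C)(C)O1 | intermediate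
52 | right-wing alcohol C15–C40: 35-OH, 17,21,29,33-tetra-O-TBS, 25,27-acetonide, C15=CH2 | CCCC[C@H](C)[C@H](O)C[C@H](O[Si](C)(C)C(C)(C)C)CCC[C@H](O[Si](C)(C)C(C)(C)C)C[C@@H]1C[C@H](CCC[C@H](O[Si](C)(C)C(C)(C)C)CCC[C@H](O[Si](C)(C)C(C)(C)C)CC=C)OC(C)(C)O1 | intermediate
53 | seco 2-ynoate ester: O35 acylated by 18, terminal alkenes at C14 and C15 | CCCC[C@H](C)[C@H](OC(=O)C#CCCC[C@H]2C[C@@H](CCC[C@@H](O[Si](C)(C)C(C)(C)C)C=C)OC(C)(C)O2)C[C@H](O[Si](C)(C)C(C)(C)C)CCC[C@H](O[Si](C)(C)C(C)(C)C)C[C@@H]1C[C@H](CCC[C@H](O[Si](C)(C)C(C)(C)C)CCC[C@H](O[Si](C)(C)C(C)(C)C)CC=C)OC(C)(C)O1 | intermediate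
54 | seco (2Z)-3-methyl-2-enoate ester, otherwise as 53 | CCCC[C@H](C)[C@H](OC(=O)/C=C(C)\CCC[C@H]2C[C@@H](CCC[C@@H](O[Si](C)(C)C(C)(C)C)C=C)OC(C)(C)O2)C[C@H](O[Si](C)(C)C(C)(C)C)CCC[C@H](O[Si](C)(C)C(C)(C)C)C[C@@H]1C[C@H](CCC[C@H](O[Si](C)(C)C(C)(C)C)CCC[C@H](O[Si](C)(C)C(C)(C)C)CC=C)OC(C)(C)O1 | intermediate
55 | protected 36-membered lactone with C14=C15 (E/Z): 13,17,21,29,33-penta-O-TBS, 7,9- and 25,27-acetonides | CCCC[C@H](C)[C@H]1C[C@H](O[Si](C)(C)C(C)(C)C)CCC[C@H](O[Si](C)(C)C(C)(C)C)C[C@@H]2C[C@H](CCC[C@H](O[Si](C)(C)C(C)(C)C)CCC[C@H](O[Si](C)(C)C(C)(C)C)CC=C[C@H](O[Si](C)(C)C(C)(C)C)CCC[C@@H]3C[C@H](CCC/C(C)=C\C(=O)O1)OC(C)(C)O3)OC(C)(C)O2 | intermediate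
56 | protected 36-membered lactone, C14–C15 saturated, otherwise as 55 | CCCC[C@H](C)[C@H]1C[C@H](O[Si](C)(C)C(C)(C)C)CCC[C@H](O[Si](C)(C)C(C)(C)C)C[C@@H]2C[C@H](CCC[C@H](O[Si](C)(C)C(C)(C)C)CCC[C@H](O[Si](C)(C)C(C)(C)C)CCC[C@H](O[Si](C)(C)C(C)(C)C)CCC[C@@H]3C[C@H](CCC/C(C)=C\C(=O)O1)OC(C)(C)O3)OC(C)(C)O2 | intermediate
57 | CNP0126363.4: 36-membered (Z)-3-methyl-2-enoate lactone with hydroxyls at C7, C9, C13, C17, C21, C25, C27, C29 and C33 and a hexan-2-yl group on C35 | CCCC[C@H](C)[C@H]1C[C@H](O)CCC[C@H](O)C[C@@H](O)C[C@@H](O)CCC[C@H](O)CCC[C@H](O)CCC[C@H](O)CCC[C@@H](O)C[C@@H](O)CCC/C(C)=C\C(=O)O1 | target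

**Totals**
Total step count: 40. Longest linear sequence: 22 steps (steps 18–25, 27–35 and 36–40, from 26 to 57).

**Steps most likely to fail**

Step 38 (macrocyclising metathesis). Intermolecular metathesis could outrun ring closure at the slowly reacting allylic silyl ether terminus, giving oligomers, or the terminal alkenes could migrate before closure and give ring-contracted lactones. The fallback sets out from 15 and 51 and comes back at 55. The C14=C15 bond is made first by cross-metathesis of 51 with an excess of 15 (second-generation Hoveyda–Grubbs catalyst RuCl2(=CH-C6H4-2-OiPr)(H2IMes), CH2Cl2, 40 °C), which should give the C2–C40 silyl alkyne F1. Methanolysis (K2CO3, MeOH) gives the terminal alkyne F2, and n-BuLi then CO2 gives the 2-ynoic acid F3. DDQ removes the 4-methoxybenzyl group to give the seco hydroxy acid F4. Shiina macrolactonisation (2-methyl-6-nitrobenzoic anhydride, DMAP, high dilution) closes the ring at O35–C1 to the macrocyclic ynoate F5, and Me2CuLi at −78 °C then gives 55.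

Step 31 (three-component linchpin coupling). The silyl shift could occur too early or incompletely, so that the first anion adds to both epoxides in the wrong order or the relayed anion is quenched before it meets 25. The fallback sets out from 5 and 43 and comes back at 48. 2-Lithio-1,3-dithiane (7, from 5 and n-BuLi) opens 43 at C28 to give the hydroxy dithiane F6; TBSCl and imidazole give its C29 silyl ether F7. Lithiation of F7 (t-BuLi, THF/HMPA, −78 °C) and addition of 25 then give 48 by a second Corey–Seebach epoxide opening.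

Step 37 (carbocupration on the full seco ester). The alkenylcopper (allenoate) intermediate could equilibrate before protonation and erode the Z geometry, and the isomers would be hard to separate on this large substrate. The fallback sets out from 16 and 52 and comes back at 54. The lithium acetylide of 16 is trapped with methyl chloroformate to give the methyl ynoate F8. Me2CuLi at −78 °C gives the methyl (Z)-enoate F9, purified from any E isomer at this small stage, and LiOH in THF/MeOH/H2O gives the (Z)-enoic acid F10. Esterification of F10 with 52 (2-methyl-6-nitrobenzoic anhydride, DMAP, Et3N) gives 54.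

Further compounds
F1 | step 38 | cross-metathesis product C2–C40: C14=C15 (E/Z), silyl alkyne at C2, 35-O-(4-methoxybenzyl), otherwise protected as 55 | CCCC[C@H](C)[C@H](OCc1ccc(OC)cc1)C[C@H](O[Si](C)(C)C(C)(C)C)CCC[C@H](O[Si](C)(C)C(C)(C)C)C[C@@H]1C[C@H](CCC[C@H](O[Si](C)(C)C(C)(C)C)CCC[C@H](O[Si](C)(C)C(C)(C)C)CC=C[C@H](O[Si](C)(C)C(C)(C)C)CCC[C@@H]2C[C@H](CCCC#C[Si](C)(C)C)OC(C)(C)O2)OC(C)(C)O1
F2 | step 38 | terminal alkyne from F1 | CCCC[C@H](C)[C@H](OCc1ccc(OC)cc1)C[C@H](O[Si](C)(C)C(C)(C)C)CCC[C@H](O[Si](C)(C)C(C)(C)C)C[C@@H]1C[C@H](CCC[C@H](O[Si](C)(C)C(C)(C)C)CCC[C@H](O[Si](C)(C)C(C)(C)C)CC=C[C@H](O[Si](C)(C)C(C)(C)C)CCC[C@@H]2C[C@H](CCCC#C)OC(C)(C)O2)OC(C)(C)O1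
F3 | step 38 | 2-ynoic acid from F2, 35-O-(4-methoxybenzyl) | CCCC[C@H](C)[C@H](OCc1ccc(OC)cc1)C[C@H](O[Si](C)(C)C(C)(C)C)CCC[C@H](O[Si](C)(C)C(C)(C)C)C[C@@H]1C[C@H](CCC[C@H](O[Si](C)(C)C(C)(C)C)CCC[C@H](O[Si](C)(C)C(C)(C)C)CC=C[C@H](O[Si](C)(C)C(C)(C)C)CCC[C@@H]2C[C@H](CCCC#CC(O)=O)OC(C)(C)O2)OC(C)(C)O1
F4 | step 38 | seco hydroxy 2-ynoic acid (35-OH) | CCCC[C@H](C)[C@H](O)C[C@H](O[Si](C)(C)C(C)(C)C)CCC[C@H](O[Si](C)(C)C(C)(C)C)C[C@@H]1C[C@H](CCC[C@H](O[Si](C)(C)C(C)(C)C)CCC[C@H](O[Si](C)(C)C(C)(C)C)CC=C[C@H](O[Si](C)(C)C(C)(C)C)CCC[C@@H]2C[C@H](CCCC#CC(O)=O)OC(C)(C)O2)OC(C)(C)O1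
F5 | step 38 | macrocyclic 2-ynoate lactone with C14=C15 | CCCC[C@H](C)[C@H]1C[C@H](O[Si](C)(C)C(C)(C)C)CCC[C@H](O[Si](C)(C)C(C)(C)C)C[C@@H]2C[C@H](CCC[C@H](O[Si](C)(C)C(C)(C)C)CCC[C@H](O[Si](C)(C)C(C)(C)C)CC=C[C@H](O[Si](C)(C)C(C)(C)C)CCC[C@@H]3C[C@H](CCCC#CC(=O)O1)OC(C)(C)O3)OC(C)(C)O2
F6 | step 31 | C27–C40 hydroxy dithiane: 1,3-dithian-2-yl (C27) on C28, 29-OH, 33-O-TBS, 35-O-(4-methoxybenzyl) | CCCC[C@H](C)[C@H](OCc1ccc(OC)cc1)C[C@H](O[Si](C)(C)C(C)(C)C)CCC[C@H](O)CC1SCCCS1
F7 | step 31 | 29-O-TBS ether of F6 | CCCC[C@H](C)[C@H](OCc1ccc(OC)cc1)C[C@H](O[Si](C)(C)C(C)(C)C)CCC[C@H](O[Si](C)(C)C(C)(C)C)CC1SCCCS1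
F8 | step 37 | methyl 2-ynoate of the left wing (methyl ester of 18) | COC(=O)C#CCCC[C@H]1C[C@@H](CCC[C@@H](O[Si](C)(C)C(C)(C)C)C=C)OC(C)(C)O1
F9 | step 37 | methyl (2Z)-3-methyl-2-enoate of the left wing | COC(=O)/C=C(C)\CCC[C@H]1C[C@@H](CCC[C@@H](O[Si](C)(C)C(C)(C)C)C=C)OC(C)(C)O1
F10 | step 37 | (2Z)-3-methyl-2-enoic acid of the left wing | OC(=O)/C=C(C)\CCC[C@H]1C[C@@H](CCC[C@@H](O[Si](C)(C)C(C)(C)C)C=C)OC(C)(C)O1
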